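TBS = tert-butyldimethylsilyl, TIPS = triisopropylsilyl. Atom labels (O1, C2–C6, C1'–C3') follow the oxane numbering of the target throughout.

## Structural features

Blepharocalyxin C (31) is an oxane substituted at four ring carbons: C2 carries a 4-hydroxyphenyl group, C3 a branched seven-carbon chain joined through C1', C4 a hydroxyl and C6 a 2-(4-hydroxyphenyl)ethyl arm. Formally it is two 1,7-diarylheptanoid units joined by the C3–C1' bond, one of them folded into the ring through O1. All six stereocentres are S: C2, C3, C4 and C1' are contiguous, C6 is 1,3 to C2 across O1, and C3' sits alone on the chain. In the chair the C2 aryl, the C3 chain and the C6 arm are equatorial and the C4 hydroxyl is axial. The fragile elements are the four free phenols, the 4-hydroxystyrene (acid, oxidants, radicals) and the C2–O1 bond, a 4-hydroxybenzylic ether that can open to a quinone methide under acid or base. The real difficulty is the crowded C3–C1' junction: two adjacent tertiary stereocentres, one on the ring beside the aryl-bearing C2 and one carrying the styrene, neither open to simple substrate control. The key step exploits two facts about the ring. C2 bears both O1 and an electron-rich 4-oxyphenyl group, so it is the oxidised form of the CH2 of a 4-silyloxybenzyl ether on the C6 oxygen. C3 lies α to the C4 oxygen function, so it can be the nucleophilic carbon of a C3=C4 enol, and joining C2 to C3 by oxidation closes the oxane.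

## Logic of the disconnections

**31 to 30.** The five O–Si bonds are cut last. Masking all four phenols and the C3' hydroxyl as silyl ethers lets oxidant, hydride and carbene chemistry run on phenol-free intermediates, and one fluoride step ends the synthesis. The forward step must be buffered, because the freed 4-hydroxyphenyl group at C2 can push open the C2–O1 bond.

**30 to 29.** The C4–H bond is cut, turning the carbinol into a ketone. The ketone is what the ring-forming chemistry delivers, and it makes C3 correctable by enolisation. One stereocentre disappears. The forward reduction must deliver hydride along the equatorial trajectory to give the axial alcohol.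

**29 to 25 and 28 (28 from 26).** The styrene C=C bond is cut. A 4-oxystyrene would not survive the quinone oxidant of the key step, whereas the bare vinyl group of 25 does, so the oxidisable aryl alkene is absent from all earlier intermediates. The forward step is a metathesis at a hindered, α-branched vinyl group; it must be E-selective and must not move the double bond into C1'.

**25 to 23.** A carboxyl carbon is put back on C3. The ester makes C3, not C5, the enol carbon, and it acidifies C3 for the C3–C1' bond formation. Its removal must be mild enough for five silyl ethers, hence an allyl ester cleaved at room temperature; a methyl ester would need hot halide, which strips aryl silyl ethers. Removal must also leave C3 in its thermodynamic configuration.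

**23 to 21 (key).** The C2–C3 bond is cut and the oxane opens. C2 becomes the CH2 of a benzylic ether on the C6 oxygen and C3 the α-carbon of a β-keto ester. The ring and two stereocentres vanish, leaving a chain whose three stereocentres (C6, C1', C3') are isolated from one another. The forward step must oxidise one C–H bond among many, close through carbon and not oxygen, and pass through a chair that gives 2,6-cis. The aryl ring that becomes cationic carries the more robust TIPS group.

**21 to 14 and 20.** The C3–C1' bond is cut, the most convergent cut available, giving two halves of similar size. The forward step must be an allylic alkylation that attacks the internal allyl carbon and chooses one face, fixing C1' by catalyst control.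

**14 to 11 and 13, then 11 to 10 to 6 and 9 (9 from 8 from 7; 13 from 12).** The C3–C4 bond of the keto ester is cut to an aldehyde and a diazoacetate, and the benzylic C–O bond to an alcohol and an imidate. Both forward steps run without base, so the β-oxygenated carbonyl compounds cannot eliminate. The etherification must be acid-catalysed yet spare the aryl silyl ethers.

**20 to 19 to 18 to 16 and 17, then 16 to 15 to 6.** The enoate C=C bond is cut (olefination), framed by redox and protection steps. This is routine chemistry; the olefination must be E-selective and mild towards a β-silyloxy aldehyde.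

**6 to 5 to 3 to 1.** The carbinol C–H bond is cut (asymmetric hydrogenation) and then the C2–C3 bond of the keto ester (decarboxylative Claisen). Both 14 and 20 contain the same (S)-configured ArCH2CH2–CH(O)–CH2 unit, so one catalytic enantioselective step sets both C6 and C3'. The hydrogenation must be highly enantioselective, since the error would enter the target twice.

## Other disconnections considered

**Alternative 1:** Petasis–Ferrier rearrangement. The cut is C5–C6. Forward, Me2AlCl would ionise the 4-methylene-1,3-dioxane A1 between C6 and the enol oxygen, and the aluminium enolate would close C5 onto the C6 oxocarbenium ion to give ketone A2.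
- In its favour: this is an established route to 2,6-cis-tetrahydropyran-4-ones. No oxidant is involved, so the complete styrene chain is carried through and no cross-metathesis is needed. No quaternary carbon is made, no ester is removed, and C3 is fixed before the ring forms. On these points it is better than the chosen plan.
- On 2,6-cis control it is the equal of the chosen plan: both close an oxocarbenium ion onto an enol-type carbon through a chair.
- Against it: the C2 aryl must be electron-poor (the mesylate in A1), or the Lewis acid would ionise the benzylic C2–O1 bond instead. Removing that sulfonate later needs strongly basic or nucleophilic conditions that clash with aryl silyl ethers. A1 also demands acyclic material with the contiguous C2/C3/C1' triad already set, harder than the three isolated centres of 21. Methylenation of a hindered dioxanone carbonyl and a Lewis acid beside a 4-silyloxystyrene add risk.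
- Step economy: what is saved after the ring closure is likely spent on the triad and the sulfonate, so roughly equal.

**Alternative 2:** Chromium-catalysed hetero-Diels–Alder. The cuts are O1–C2 and C5–C6. Forward, aldehyde A4 would add across the termini of diene A3 under CrCl(L) (trivalent chromium; L is the tridentate Schiff base from cis-1-amino-2-indanol and 3-(1-adamantyl)-5-methylsalicylaldehyde), giving the dihydropyran silyl enol ether A5.
- In its favour: two bonds and the ring form in one step from two large pieces, and an endo transition state gives 2,6-cis under catalyst control. The styrene is untouched. Hydrolysis of A5 would give the C4 ketone with C3 set thermodynamically, three steps from the target. On convergence and step count it is better than the chosen plan; on 2,6-cis control it is equal.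
- Against it: A3 is a 1-aryl-3-silyloxy diene with a branched, stereogenic substituent on C3, far less reactive than the oxygen-rich, alkyl-substituted dienes this catalyst class is known for. The catalyst would have to set C2 and C6 at once while overriding C1'; in the chosen plan C6 comes from a reliable hydrogenation and only C2 from the cyclisation. Making A3 requires enolising a cross-conjugated ketone whose neighbouring C1' centre can epimerise by dienolisation. A stepwise Mukaiyama aldol pathway could also erode selectivity.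
- Overall: shorter, but resting on a less certain substrate class.

**Alternative 3:** Flavoenzyme quinone methide cyclisation. The cut is O1–C2. Forward, a flavin-dependent 4-alkylphenol oxidase of the vanillyl-alcohol oxidase family with O2 would dehydrogenate the free 4-hydroxybenzyl group of diol A6 to the p-quinone methide, and the C6 hydroxyl would add to the methide carbon to give A7.
- Mechanistically it mirrors the chosen plan and is its equal in logic: both oxidise the benzylic C2–H of a 4-oxybenzyl unit and trap the electrophile internally. Here C2–C3 is in place and O1–C2 forms; in the chosen plan it is the reverse.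
- In its favour: the oxidant is O2 in water near neutral pH, the reacting phenol needs no protection, and A7 already has C4 at the alcohol level, so only desilylation remains. On mildness and on steps after the ring closure it is better than the chosen plan.
- Against it: these enzymes act on small 4-alkylphenols, and A6 is large, lipophilic and carries four silyl ethers. Within the active site the methide is normally captured by water or tautomerises to the alkene, here across C2–C3, in competition with the C6 hydroxyl. The C2 configuration would depend on the protein. A6 also needs C3, C4, C6 and C1' set in an open chain, a harder task than making 21.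
- Overall: attractive on paper, but far less predictable, and any gain at the end is paid for earlier.

Key step: step 16

Assumption: C3 of 21–24 is written without a descriptor, because it is labile in 21 (epimers and enol) and uncontrolled but irrelevant in 23; every other descriptor agrees with 31.

## Route

Step 1
Reactants: 1 3-(4-hydroxyphenyl)propanoic acid
Product: 3 3-[4-(TBS-oxy)phenyl]propanoic acid, via bis-silylated acid 2 (not isolated)
Conditions: TBSCl (2.3 equiv), imidazole, DMF, rt; then AcOH/THF/H2O, rt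
Reagents that add atoms: tert-butyldimethylsilyl chloride, CC(C)(C)[Si](C)(C)Cl
Why: Phenol and acid are both silylated, and the far more labile silyl ester is then hydrolysed by mild aqueous acid that an aryl silyl ether tolerates.

Step 2
Reactants: 3 3-[4-(TBS-oxy)phenyl]propanoic acid
Product: 5 methyl 3-oxo-5-[4-(TBS-oxy)phenyl]pentanoate, via acyl imidazolide 4 (not isolated)
Conditions: CDI, THF, rt; then KO2CCH2CO2Me, MgCl2, THF, rt to 45 °C; aqueous citric acid
Reagents that add atoms: potassium methyl malonate, COC(=O)CC(=O)[O-].[K+]; 1,1'-carbonyldiimidazole, O=C(n1ccnc1)n1ccnc1 (imidazolyl group of 4 only)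
Why: Masamune–Brooks decarboxylative Claisen condensation: the magnesium malonate half-ester is acylated by the imidazolide and loses CO2, under near-neutral conditions that leave the aryl silyl ether intact.

Step 3
Reactants: 5 methyl 3-oxo-5-[4-(TBS-oxy)phenyl]pentanoate
Product: 6 methyl (3S)-3-hydroxy-5-[4-(TBS-oxy)phenyl]pentanoate
Conditions: H2 (50 bar), [RuCl(p-cymene)((S)-BINAP)]Cl (0.5 mol %), MeOH, 50 °C
Reagents that add atoms: none
Why: Noyori asymmetric hydrogenation of a β-keto ester; the divalent ruthenium (S)-BINAP catalyst should give the (S)-carbinol by the sense of induction known for alkyl β-keto esters. This one centre later becomes both C6 and C3'.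

Step 4
Reactants: 7 4-hydroxybenzyl alcohol
Product: 8 [4-(TIPS-oxy)phenyl]methanol
Conditions: NaH (1.0 equiv), THF, 0 °C; then TIPSCl (1.0 equiv), 0 °C to rt
Reagents that add atoms: triisopropylsilyl chloride, CC(C)[Si](Cl)(C(C)C)C(C)C
Why: One equivalent of base forms only the phenoxide (about five pKa units more acidic than the benzylic alcohol), which is silylated selectively.

Step 5
Reactants: 8 [4-(TIPS-oxy)phenyl]methanol
Product: 9 4-(TIPS-oxy)benzyl 2,2,2-trichloroacetimidate
Conditions: Cl3CCN, DBU (5 mol %), CH2Cl2, 0 °C; used crude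
Reagents that add atoms: trichloroacetonitrile, ClC(Cl)(Cl)C#N
Why: Base-catalysed addition of the alcohol to the nitrile, as in the preparation of the 4-methoxybenzyl imidate; the electron-rich imidate is used at once.

Step 6
Reactants: 6 methyl (3S)-3-hydroxy-5-[4-(TBS-oxy)phenyl]pentanoate; 9 4-(TIPS-oxy)benzyl 2,2,2-trichloroacetimidate
Product: 10 methyl (3S)-5-[4-(TBS-oxy)phenyl]-3-{[4-(TIPS-oxy)phenyl]methoxy}pentanoate
Conditions: 9 (1.5 equiv), La(OTf)3 (5 mol %), toluene, rt
Reagents that add atoms: none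
Why: Acid-catalysed O-benzylation by a trichloroacetimidate; no alkoxide is formed, so the β-hydroxy ester cannot undergo retro-aldol cleavage or elimination, and the C–O bond at the stereocentre is untouched.

Step 7
Reactants: 10 methyl (3S)-5-[4-(TBS-oxy)phenyl]-3-{[4-(TIPS-oxy)phenyl]methoxy}pentanoate
Product: 11 (3S)-5-[4-(TBS-oxy)phenyl]-3-{[4-(TIPS-oxy)phenyl]methoxy}pentanal
Conditions: i-Bu2AlH (1.1 equiv), CH2Cl2, −78 °C; Rochelle salt
Reagents that add atoms: none
Why: Partial reduction of a methyl ester; the β-alkoxy group stabilises the tetrahedral aluminium intermediate at −78 °C, so the aldehyde is released only on work-up.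

Step 8
Reactants: 12 glycine allyl ester 4-toluenesulfonate
Product: 13 allyl diazoacetate
Conditions: NaNO2, H2O/CH2Cl2, cat. H2SO4, −5 to 0 °C; used as a CH2Cl2 solution
Reagents that add atoms: sodium nitrite, [Na+].[O-]N=O
Why: Classical diazotisation of an α-amino ester; the electron-poor diazo compound is extracted into CH2Cl2 as it forms.

Step 9
Reactants: 11 (3S)-5-[4-(TBS-oxy)phenyl]-3-{[4-(TIPS-oxy)phenyl]methoxy}pentanal; 13 allyl diazoacetate
Product: 14 allyl (5S)-3-oxo-7-[4-(TBS-oxy)phenyl]-5-{[4-(TIPS-oxy)phenyl]methoxy}heptanoate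
Conditions: SnCl2 (0.2 equiv), CH2Cl2, rt
Reagents that add atoms: none
Why: Roskamp reaction: Lewis-acid-promoted addition of the diazoacetate to the aldehyde, then a 1,2-hydride shift with loss of N2, gives the β-keto ester without base, so the β-alkoxy aldehyde cannot eliminate.

Step 10
Reactants: 6 methyl (3S)-3-hydroxy-5-[4-(TBS-oxy)phenyl]pentanoate
Product: 15 methyl (3S)-3-(TBS-oxy)-5-[4-(TBS-oxy)phenyl]pentanoate
Conditions: TBSCl (1.3 equiv), imidazole, DMF, rt
Reagents that add atoms: tert-butyldimethylsilyl chloride, CC(C)(C)[Si](C)(C)Cl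
Why: Standard silylation of a secondary alcohol.

Step 11
Reactants: 15 methyl (3S)-3-(TBS-oxy)-5-[4-(TBS-oxy)phenyl]pentanoate
Product: 16 (3S)-3-(TBS-oxy)-5-[4-(TBS-oxy)phenyl]pentanal
Conditions: i-Bu2AlH (1.1 equiv), CH2Cl2, −78 °C; Rochelle salt
Reagents that add atoms: none
Why: Partial reduction of the ester to the aldehyde at low temperature, as in step 7.

Step 12
Reactants: 16 (3S)-3-(TBS-oxy)-5-[4-(TBS-oxy)phenyl]pentanal; 17 triethyl phosphonoacetate
Product: 18 ethyl (2E,5S)-5-(TBS-oxy)-7-[4-(TBS-oxy)phenyl]hept-2-enoate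
Conditions: LiCl, i-Pr2NEt, MeCN, rt
Reagents that add atoms: none
Why: Horner–Wadsworth–Emmons olefination under Masamune–Roush conditions; the weak amine base is enough for the lithium-chelated phosphonate and spares the β-silyloxy aldehyde and the aryl silyl ether, and the stabilised ylide gives the E-enoate.

Step 13
Reactants: 18 ethyl (2E,5S)-5-(TBS-oxy)-7-[4-(TBS-oxy)phenyl]hept-2-enoate
Product: 19 (2E,5S)-5-(TBS-oxy)-7-[4-(TBS-oxy)phenyl]hept-2-en-1-ol
Conditions: i-Bu2AlH (2.3 equiv), CH2Cl2, −78 °C; Rochelle salt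
Reagents that add atoms: none
Why: 1,2-Reduction of an enoate to the allylic alcohol by an aluminium hydride, without conjugate reduction.

Step 14
Reactants: 19 (2E,5S)-5-(TBS-oxy)-7-[4-(TBS-oxy)phenyl]hept-2-en-1-ol
Product: 20 (2E,5S)-5-(TBS-oxy)-7-[4-(TBS-oxy)phenyl]hept-2-en-1-yl methyl carbonate
Conditions: ClCO2Me, pyridine, CH2Cl2, 0 °C
Reagents that add atoms: methyl chloroformate, COC(=O)Cl
Why: Acylation of the primary allylic alcohol gives the linear carbonate that iridium catalysts ionise readily.

Step 15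
Reactants: 14 allyl (5S)-3-oxo-7-[4-(TBS-oxy)phenyl]-5-{[4-(TIPS-oxy)phenyl]methoxy}heptanoate; 20 (2E,5S)-5-(TBS-oxy)-7-[4-(TBS-oxy)phenyl]hept-2-en-1-yl methyl carbonate
Product: 21 allyl (5S)-3-oxo-7-[4-(TBS-oxy)phenyl]-2-{(3S,5S)-5-(TBS-oxy)-7-[4-(TBS-oxy)phenyl]hept-1-en-3-yl}-5-{[4-(TIPS-oxy)phenyl]methoxy}heptanoate (both epimers at the keto ester α-carbon)
Conditions: [Ir(cod)Cl]2 (2 mol %), (Ra,R,R)-L (4 mol %; L = O,O'-(1,1'-binaphthalene-2,2'-diyl) N,N-bis(1-phenylethyl)phosphoramidite), activated with n-PrNH2 then evaporated; 14 (1.2 equiv), THF, rt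
Reagents that add atoms: none
Why: Iridium-catalysed asymmetric allylic alkylation of a stabilised enolate: attack at the substituted allyl terminus gives the branched product, and the methoxide released from the carbonate is consumed at once by the acidic keto ester. The ligand fixes C1' (the (Ra,R,R) enantiomer is the one expected to give 1'S; both are available, so the assignment would be checked on the first run), the remote C3' centre should have little influence, and C3 forms as an inconsequential epimer mixture.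

Step 16
Reactants: 21 allyl (5S)-3-oxo-7-[4-(TBS-oxy)phenyl]-2-{(3S,5S)-5-(TBS-oxy)-7-[4-(TBS-oxy)phenyl]hept-1-en-3-yl}-5-{[4-(TIPS-oxy)phenyl]methoxy}heptanoate
Product: 23 allyl (2R,6S)-4-oxo-6-{2-[4-(TBS-oxy)phenyl]ethyl}-3-{(3S,5S)-5-(TBS-oxy)-7-[4-(TBS-oxy)phenyl]hept-1-en-3-yl}-2-[4-(TIPS-oxy)phenyl]oxane-3-carboxylate (C3 epimers), via (E)-oxocarbenium ion 22 (not isolated)
Conditions: DDQ (1.5 equiv), 2,6-dichloropyridine (3 equiv), LiClO4 (1 equiv), 4 Å MS, ClCH2CH2Cl, 0 °C to rt
Reagents that add atoms: none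
Why: Proposed new method: DDQ should take an electron and then a hydrogen atom (net hydride) from the only C–H bond that is both benzylic to the 4-silyloxyarene and α to an ether oxygen, giving the (E)-oxocarbenium ion 22, which the hydrogen-bonded C3=C4 enol of the β-keto ester should capture through C3; the closest known reaction type is the DDQ-mediated oxidative cyclisation of 4-alkoxybenzyl ethers onto tethered enol acetates to give 2,6-cis-tetrahydropyran-4-ones, supported by DDQ-mediated dehydrogenative coupling of benzylic ethers with 1,3-dicarbonyl compounds, and the new elements are a β-keto ester enol as internal nucleophile and the quaternary C3 it creates. The oxane closes in a 6-(enolendo)-endo-trig mode, endo also with respect to C2=O1+. C2 is set by a chair transition state in which the C6 arm, anchored by the preset C6 centre, and the aryl group of the (E)-oxocarbenium ion are both equatorial, giving 2,6-cis; this is also the thermodynamic isomer if the closure is reversible. The quaternary C3 is not controlled and need not be, since step 17 removes the ester and resets C3. Site selectivity rests on the α-oxygen, which the arylethyl CH2 groups lack, on the electron-poor keto ester that makes the C2–H of the product much less hydridic, and on the absence of the styrene, a terminal vinyl group being inert to DDQ. Attack through the enol oxygen would give a six-membered mixed acetal that can re-ionise, so the irreversible attack through carbon should prevail. 2,6-Dichloropyridine buffers the acidic hydroquinone, LiClO4 supports the ion pair and enolisation, and TIPS on the ring that carries the charge resists desilylation to a quinone methide.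

Step 17
Reactants: 23 allyl (2R,6S)-4-oxo-6-{2-[4-(TBS-oxy)phenyl]ethyl}-3-{(3S,5S)-5-(TBS-oxy)-7-[4-(TBS-oxy)phenyl]hept-1-en-3-yl}-2-[4-(TIPS-oxy)phenyl]oxane-3-carboxylate
Product: 25 (2S,3R,6S)-6-{2-[4-(TBS-oxy)phenyl]ethyl}-3-{(3S,5S)-5-(TBS-oxy)-7-[4-(TBS-oxy)phenyl]hept-1-en-3-yl}-2-[4-(TIPS-oxy)phenyl]oxan-4-one, via β-keto acid 24 (not isolated)
Conditions: Pd(PPh3)4 (5 mol %), morpholine (5 equiv), THF, rt; then 45 °C
Reagents that add atoms: none
Why: Palladium-catalysed deallylation and decarboxylation of an allyl β-keto ester: zerovalent palladium ionises the allyl ester, morpholine takes the allyl group, and the quaternary β-keto acid loses CO2. The C3 enol ketonises by axial protonation, and amine-mediated enolisation equilibrates C3 to the epimer with the chain equatorial and trans to the C2 aryl (3R); no halide or heat threatens the silyl ethers.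

Step 18
Reactants: 26 4-acetoxystyrene
Product: 28 tert-butyldimethyl(4-vinylphenoxy)silane, via sodium 4-vinylphenoxide 27 (not isolated)
Conditions: NaOMe (1.0 equiv), MeOH, 0 °C; evaporate; TBSCl, THF, 0 °C to rt
Reagents that add atoms: tert-butyldimethylsilyl chloride, CC(C)(C)[Si](C)(C)Cl; sodium methoxide, C[O-].[Na+] (sodium of 27 only)
Why: Methanolysis of the aryl acetate gives the phenoxide, which is silylated directly, so the polymerisation-prone free 4-vinylphenol is never handled.

Step 19
Reactants: 25 (2S,3R,6S)-6-{2-[4-(TBS-oxy)phenyl]ethyl}-3-{(3S,5S)-5-(TBS-oxy)-7-[4-(TBS-oxy)phenyl]hept-1-en-3-yl}-2-[4-(TIPS-oxy)phenyl]oxan-4-one; 28 tert-butyldimethyl(4-vinylphenoxy)silane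
Product: 29 (2S,3R,6S)-3-{(1E,3S,5S)-5-(TBS-oxy)-1,7-bis[4-(TBS-oxy)phenyl]hept-1-en-3-yl}-6-{2-[4-(TBS-oxy)phenyl]ethyl}-2-[4-(TIPS-oxy)phenyl]oxan-4-one
Conditions: RuCl2(=CHPh)(H2IMes)(PCy3) (second-generation Grubbs catalyst, 10 mol %), 28 (4 equiv, in portions), 1,4-benzoquinone (10 mol %), CH2Cl2, 40 °C
Reagents that add atoms: none
Why: Olefin cross-metathesis between a hindered monosubstituted alkene that does not homodimerise and an excess of a styrene, with loss of ethene; the E-alkene is the thermodynamic product, and benzoquinone suppresses ruthenium hydride migration of the double bond towards C1'.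

Step 20
Reactants: 29 (2S,3R,6S)-3-{(1E,3S,5S)-5-(TBS-oxy)-1,7-bis[4-(TBS-oxy)phenyl]hept-1-en-3-yl}-6-{2-[4-(TBS-oxy)phenyl]ethyl}-2-[4-(TIPS-oxy)phenyl]oxan-4-one
Product: 30 (2S,3S,4S,6S)-3-{(1E,3S,5S)-5-(TBS-oxy)-1,7-bis[4-(TBS-oxy)phenyl]hept-1-en-3-yl}-6-{2-[4-(TBS-oxy)phenyl]ethyl}-2-[4-(TIPS-oxy)phenyl]oxan-4-ol
Conditions: LiBH(s-Bu)3 (1.5 equiv), THF, −78 °C; then pH 7 buffer, 30% H2O2, 0 °C
Reagents that add atoms: none
Why: The bulky hydride should approach the chair ketone along the equatorial trajectory, away from the axial hydrogens at C2 and C6, giving the axial C4 alcohol (4S) cis to the C3 chain, as is usual for 2-substituted cyclohexanones and 2,6-cis-tetrahydropyran-4-ones; the neutral oxidative work-up spares the aryl silyl ethers.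

Step 21
Reactants: 30 (2S,3S,4S,6S)-3-{(1E,3S,5S)-5-(TBS-oxy)-1,7-bis[4-(TBS-oxy)phenyl]hept-1-en-3-yl}-6-{2-[4-(TBS-oxy)phenyl]ethyl}-2-[4-(TIPS-oxy)phenyl]oxan-4-ol
Product: 31 blepharocalyxin C, (2S,3S,4S,6S)-3-[(1E,3S,5S)-5-hydroxy-1,7-bis(4-hydroxyphenyl)hept-1-en-3-yl]-2-(4-hydroxyphenyl)-6-[2-(4-hydroxyphenyl)ethyl]oxan-4-ol
Conditions: Bu4NF (8 equiv), AcOH (8 equiv), THF, 0 °C to rt
Reagents that add atoms: none
Why: Fluoride cleaves the four aryl silyl ethers quickly and the secondary alkyl TBS ether more slowly; the acetic acid buffer keeps the phenoxide concentration low, so the 4-hydroxybenzylic C2–O1 bond should not open to a quinone methide and no stereocentre is touched.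

## Compound list

1 | 3-(4-hydroxyphenyl)propanoic acid | OC(=O)CCc1ccc(O)cc1 | starting material
2 | tert-butyldimethylsilyl 3-[4-(TBS-oxy)phenyl]propanoate | CC(C)(C)[Si](C)(C)OC(=O)CCc1ccc(O[Si](C)(C)C(C)(C)C)cc1 | intermediate (not isolated)
3 | 3-[4-(TBS-oxy)phenyl]propanoic acid | OC(=O)CCc1ccc(O[Si](C)(C)C(C)(C)C)cc1 | intermediate
4 | 1-{3-[4-(TBS-oxy)phenyl]propanoyl}imidazole | O=C(CCc1ccc(O[Si](C)(C)C(C)(C)C)cc1)n1ccnc1 | intermediate (not isolated)
5 | methyl 3-oxo-5-[4-(TBS-oxy)phenyl]pentanoate | COC(=O)CC(=O)CCc1ccc(O[Si](C)(C)C(C)(C)C)cc1 | intermediate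
6 | methyl (3S)-3-hydroxy-5-[4-(TBS-oxy)phenyl]pentanoate | COC(=O)C[C@@H](O)CCc1ccc(O[Si](C)(C)C(C)(C)C)cc1 | intermediate
7 | 4-hydroxybenzyl alcohol | OCc1ccc(O)cc1 | starting material
8 | [4-(TIPS-oxy)phenyl]methanol | OCc1ccc(O[Si](C(C)C)(C(C)C)C(C)C)cc1 | intermediate
9 | 4-(TIPS-oxy)benzyl 2,2,2-trichloroacetimidate | N=C(OCc1ccc(O[Si](C(C)C)(C(C)C)C(C)C)cc1)C(Cl)(Cl)Cl | intermediate
10 | methyl (3S)-5-[4-(TBS-oxy)phenyl]-3-{[4-(TIPS-oxy)phenyl]methoxy}pentanoate | COC(=O)C[C@@H](OCc1ccc(O[Si](C(C)C)(C(C)C)C(C)C)cc1)CCc1ccc(O[Si](C)(C)C(C)(C)C)cc1 | intermediate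
11 | (3S)-5-[4-(TBS-oxy)phenyl]-3-{[4-(TIPS-oxy)phenyl]methoxy}pentanal | O=CC[C@@H](OCc1ccc(O[Si](C(C)C)(C(C)C)C(C)C)cc1)CCc1ccc(O[Si](C)(C)C(C)(C)C)cc1 | intermediate
12 | glycine allyl ester 4-toluenesulfonate | C=CCOC(=O)C[NH3+].Cc1ccc(cc1)S(=O)(=O)[O-] | starting material
13 | allyl diazoacetate | C=CCOC(=O)C=[N+]=[N-] | intermediate
14 | allyl (5S)-3-oxo-7-[4-(TBS-oxy)phenyl]-5-{[4-(TIPS-oxy)phenyl]methoxy}heptanoate | C=CCOC(=O)CC(=O)C[C@@H](OCc1ccc(O[Si](C(C)C)(C(C)C)C(C)C)cc1)CCc1ccc(O[Si](C)(C)C(C)(C)C)cc1 | intermediate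
15 | methyl (3S)-3-(TBS-oxy)-5-[4-(TBS-oxy)phenyl]pentanoate | COC(=O)C[C@@H](O[Si](C)(C)C(C)(C)C)CCc1ccc(O[Si](C)(C)C(C)(C)C)cc1 | intermediate
16 | (3S)-3-(TBS-oxy)-5-[4-(TBS-oxy)phenyl]pentanal | O=CC[C@@H](O[Si](C)(C)C(C)(C)C)CCc1ccc(O[Si](C)(C)C(C)(C)C)cc1 | intermediate
17 | triethyl phosphonoacetate | CCOC(=O)CP(=O)(OCC)OCC | starting material
18 | ethyl (2E,5S)-5-(TBS-oxy)-7-[4-(TBS-oxy)phenyl]hept-2-enoate | CCOC(=O)/C=C/C[C@@H](O[Si](C)(C)C(C)(C)C)CCc1ccc(O[Si](C)(C)C(C)(C)C)cc1 | intermediate
19 | (2E,5S)-5-(TBS-oxy)-7-[4-(TBS-oxy)phenyl]hept-2-en-1-ol | OC/C=C/C[C@@H](O[Si](C)(C)C(C)(C)C)CCc1ccc(O[Si](C)(C)C(C)(C)C)cc1 | intermediate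
20 | (2E,5S)-5-(TBS-oxy)-7-[4-(TBS-oxy)phenyl]hept-2-en-1-yl methyl carbonate | COC(=O)OC/C=C/C[C@@H](O[Si](C)(C)C(C)(C)C)CCc1ccc(O[Si](C)(C)C(C)(C)C)cc1 | intermediate
21 | allyl (5S)-3-oxo-7-[4-(TBS-oxy)phenyl]-2-{(3S,5S)-5-(TBS-oxy)-7-[4-(TBS-oxy)phenyl]hept-1-en-3-yl}-5-{[4-(TIPS-oxy)phenyl]methoxy}heptanoate, epimers at the keto ester α-carbon | C=C[C@H](C[C@@H](O[Si](C)(C)C(C)(C)C)CCc1ccc(O[Si](C)(C)C(C)(C)C)cc1)C(C(=O)OCC=C)C(=O)C[C@@H](OCc1ccc(O[Si](C(C)C)(C(C)C)C(C)C)cc1)CCc1ccc(O[Si](C)(C)C(C)(C)C)cc1 | intermediate (key-step precursor)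
22 | (E)-oxocarbenium ion of 21 (C2=O1+) | C=C[C@H](C[C@@H](O[Si](C)(C)C(C)(C)C)CCc1ccc(O[Si](C)(C)C(C)(C)C)cc1)C(C(=O)OCC=C)C(=O)C[C@@H]([O+]=Cc1ccc(O[Si](C(C)C)(C(C)C)C(C)C)cc1)CCc1ccc(O[Si](C)(C)C(C)(C)C)cc1 | intermediate (not isolated)
23 | allyl (2R,6S)-4-oxo-6-{2-[4-(TBS-oxy)phenyl]ethyl}-3-{(3S,5S)-5-(TBS-oxy)-7-[4-(TBS-oxy)phenyl]hept-1-en-3-yl}-2-[4-(TIPS-oxy)phenyl]oxane-3-carboxylate, C3 epimers | C=C[C@H](C[C@@H](O[Si](C)(C)C(C)(C)C)CCc1ccc(O[Si](C)(C)C(C)(C)C)cc1)C2(C(=O)OCC=C)[C@@H](c3ccc(O[Si](C(C)C)(C(C)C)C(C)C)cc3)O[C@@H](CCc3ccc(O[Si](C)(C)C(C)(C)C)cc3)CC2=O | intermediate (key-step product)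
24 | (2R,6S)-4-oxo-6-{2-[4-(TBS-oxy)phenyl]ethyl}-3-{(3S,5S)-5-(TBS-oxy)-7-[4-(TBS-oxy)phenyl]hept-1-en-3-yl}-2-[4-(TIPS-oxy)phenyl]oxane-3-carboxylic acid, C3 epimers | C=C[C@H](C[C@@H](O[Si](C)(C)C(C)(C)C)CCc1ccc(O[Si](C)(C)C(C)(C)C)cc1)C2(C(=O)O)[C@@H](c3ccc(O[Si](C(C)C)(C(C)C)C(C)C)cc3)O[C@@H](CCc3ccc(O[Si](C)(C)C(C)(C)C)cc3)CC2=O | intermediate (not isolated)
25 | (2S,3R,6S)-6-{2-[4-(TBS-oxy)phenyl]ethyl}-3-{(3S,5S)-5-(TBS-oxy)-7-[4-(TBS-oxy)phenyl]hept-1-en-3-yl}-2-[4-(TIPS-oxy)phenyl]oxan-4-one | C=C[C@H](C[C@@H](O[Si](C)(C)C(C)(C)C)CCc1ccc(O[Si](C)(C)C(C)(C)C)cc1)[C@@H]2[C@@H](c3ccc(O[Si](C(C)C)(C(C)C)C(C)C)cc3)O[C@@H](CCc3ccc(O[Si](C)(C)C(C)(C)C)cc3)CC2=O | intermediate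
26 | 4-acetoxystyrene | CC(=O)Oc1ccc(C=C)cc1 | starting material
27 | sodium 4-vinylphenoxide | [Na+].[O-]c1ccc(C=C)cc1 | intermediate (not isolated)
28 | tert-butyldimethyl(4-vinylphenoxy)silane | C=Cc1ccc(O[Si](C)(C)C(C)(C)C)cc1 | intermediate
29 | (2S,3R,6S)-3-{(1E,3S,5S)-5-(TBS-oxy)-1,7-bis[4-(TBS-oxy)phenyl]hept-1-en-3-yl}-6-{2-[4-(TBS-oxy)phenyl]ethyl}-2-[4-(TIPS-oxy)phenyl]oxan-4-one | CC(C)(C)[Si](C)(C)Oc1ccc(/C=C/[C@H](C[C@@H](O[Si](C)(C)C(C)(C)C)CCc2ccc(O[Si](C)(C)C(C)(C)C)cc2)[C@@H]2[C@@H](c3ccc(O[Si](C(C)C)(C(C)C)C(C)C)cc3)O[C@@H](CCc3ccc(O[Si](C)(C)C(C)(C)C)cc3)CC2=O)cc1 | intermediate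
30 | (2S,3S,4S,6S)-3-{(1E,3S,5S)-5-(TBS-oxy)-1,7-bis[4-(TBS-oxy)phenyl]hept-1-en-3-yl}-6-{2-[4-(TBS-oxy)phenyl]ethyl}-2-[4-(TIPS-oxy)phenyl]oxan-4-ol | CC(C)(C)[Si](C)(C)Oc1ccc(/C=C/[C@H](C[C@@H](O[Si](C)(C)C(C)(C)C)CCc2ccc(O[Si](C)(C)C(C)(C)C)cc2)[C@@H]2[C@@H](c3ccc(O[Si](C(C)C)(C(C)C)C(C)C)cc3)O[C@@H](CCc3ccc(O[Si](C)(C)C(C)(C)C)cc3)C[C@@H]2O)cc1 | intermediate
31 | blepharocalyxin C | Oc1ccc(/C=C/[C@H](C[C@@H](O)CCc2ccc(O)cc2)[C@@H]2[C@@H](c3ccc(O)cc3)O[C@@H](CCc3ccc(O)cc3)C[C@@H]2O)cc1 | target

## Step count and least certain steps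

Total step count: 21. Longest linear sequence: 14 steps (1, 2, 3, 10, 11, 12, 13, 14, 15, 16, 17, 19, 20, 21).

**Step 16 (key step, proposed new method).** The most likely failures are sluggish hydride abstraction and loss of the cation before it cyclises. A silyloxy group donates less than a methoxy group, and three other electron-rich arenes compete for the oxidant. The enol carbon is hindered and only partly enolised, so capture by traces of water would give oxidative debenzylation instead of ring closure.
Fallback, known chemistry, setting out from 6, 8 and 20 and returning at 23: Claisen condensation of 6 with excess lithium enolate of allyl acetate (THF, −78 to −20 °C) would give allyl (5S)-5-hydroxy-3-oxo-7-[4-(TBS-oxy)phenyl]heptanoate F1. Oxidation of 8 with MnO2 would give 4-(TIPS-oxy)benzaldehyde F2. A Lewis-acid-mediated Maitland–Japp condensation of F1 with F2 (Knoevenagel condensation then oxa-Michael closure, for example Yb(OTf)3 in CH2Cl2) would give the 2,6-cis cyclic keto ester allyl (2S,6S)-4-oxo-6-{2-[4-(TBS-oxy)phenyl]ethyl}-2-[4-(TIPS-oxy)phenyl]oxane-3-carboxylate F3. Iridium-catalysed allylic alkylation of this cyclic β-keto ester with 20, under the conditions of step 15, would then build the quaternary C3 and C1' together and deliver 23. That last reaction type is known for cyclic β-keto esters, though the C2 aryl makes this case crowded.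

**Step 15.** Branched selectivity and facial control could erode with a β-branched, silyloxy-bearing allyl unit, and the catalyst could also ionise the allyl ester of 14.
Fallback setting out from 14 and 16 and returning at 21: Knoevenagel condensation (piperidinium acetate, 4 Å MS, CH2Cl2) would give the alkylidene keto ester allyl 2-{(3S)-3-(TBS-oxy)-5-[4-(TBS-oxy)phenyl]pentylidene}-3-oxo-7-[4-(TBS-oxy)phenyl]-5-{[4-(TIPS-oxy)phenyl]methoxy}heptanoate F4. Conjugate addition of a vinyl cuprate (CH2=CHMgBr, CuBr·SMe2, THF, −78 °C) would give 21. C1' would then depend only on weak induction from C3', so both epimers are expected and would be separated at 25, at the cost of material.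

**Step 19.** The hindered α-branched vinyl group may fail to turn over while the styrene partner is consumed by homodimerisation, and ruthenium hydrides may move the double bond towards C1'.
Fallback setting out from 25 and returning at 29, with no new intermediate: Mizoroki–Heck arylation of the vinyl group with tert-butyl(4-iodophenoxy)dimethylsilane (Pd(OAc)2, P(o-tolyl)3, Et3N, MeCN, 80 °C), which forms the same E-styrene by carbopalladation and β-hydride elimination.

**Step 17.** β-Elimination across C3–C2 through the C3 enol could open the ring, and C3 could equilibrate incompletely. Stronger base must be avoided, because elimination on the C5–C6 side would erase the C6 centre.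
Fallback setting out from 23 and returning at 25: after the same deallylation and decarboxylation, the crude mixture would be treated with catalytic camphorsulfonic acid in CH2Cl2. This would convert the ring-opened (5S)-5-hydroxy-7-[4-(TBS-oxy)phenyl]-1-[4-(TIPS-oxy)phenyl]-2-{(3S,5S)-5-(TBS-oxy)-7-[4-(TBS-oxy)phenyl]hept-1-en-3-yl}hept-1-en-3-one F5 into 25 by thermodynamically controlled oxa-Michael closure. The chair with all three substituents equatorial resets C2 and C3 together without touching C6.

**Step 20.** Hydride could arrive along the axial trajectory, if the equatorial C3 chain blocks the usual approach, or the basic reagent could enolise the hindered ketone.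
Fallback setting out from 29 and returning at 30: NaBH4 (MeOH, 0 °C) would give the equatorial alcohol, the (4R)-epimer of 30, F6. Mitsunobu inversion with 4-nitrobenzoic acid (PPh3, diisopropyl azodicarboxylate, toluene) would give the axial (4S)-4-nitrobenzoate of 30, F7. Reductive ester cleavage with i-Bu2AlH at −78 °C, which leaves aryl silyl ethers alone, would then give 30.

## Further compounds

F1 | step 16 | allyl (5S)-5-hydroxy-3-oxo-7-[4-(TBS-oxy)phenyl]heptanoate | C=CCOC(=O)CC(=O)C[C@@H](O)CCc1ccc(O[Si](C)(C)C(C)(C)C)cc1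
F2 | step 16 | 4-(TIPS-oxy)benzaldehyde | O=Cc1ccc(O[Si](C(C)C)(C(C)C)C(C)C)cc1
F3 | step 16 | allyl (2S,6S)-4-oxo-6-{2-[4-(TBS-oxy)phenyl]ethyl}-2-[4-(TIPS-oxy)phenyl]oxane-3-carboxylate (keto and enol forms) | C=CCOC(=O)C1[C@@H](c2ccc(O[Si](C(C)C)(C(C)C)C(C)C)cc2)O[C@@H](CCc2ccc(O[Si](C)(C)C(C)(C)C)cc2)CC1=O
F4 | step 15 | allyl 2-{(3S)-3-(TBS-oxy)-5-[4-(TBS-oxy)phenyl]pentylidene}-3-oxo-7-[4-(TBS-oxy)phenyl]-5-{[4-(TIPS-oxy)phenyl]methoxy}heptanoate (E/Z mixture, 5S) | C=CCOC(=O)C(=CC[C@@H](O[Si](C)(C)C(C)(C)C)CCc1ccc(O[Si](C)(C)C(C)(C)C)cc1)C(=O)C[C@@H](OCc1ccc(O[Si](C(C)C)(C(C)C)C(C)C)cc1)CCc1ccc(O[Si](C)(C)C(C)(C)C)cc1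
F0 | step 19 | none | none
F5 | step 17 | (5S)-5-hydroxy-7-[4-(TBS-oxy)phenyl]-1-[4-(TIPS-oxy)phenyl]-2-{(3S,5S)-5-(TBS-oxy)-7-[4-(TBS-oxy)phenyl]hept-1-en-3-yl}hept-1-en-3-one | C=C[C@H](C[C@@H](O[Si](C)(C)C(C)(C)C)CCc1ccc(O[Si](C)(C)C(C)(C)C)cc1)C(=Cc1ccc(O[Si](C(C)C)(C(C)C)C(C)C)cc1)C(=O)C[C@@H](O)CCc1ccc(O[Si](C)(C)C(C)(C)C)cc1
F6 | step 20 | (2S,3S,4R,6S)-epimer of 30 (equatorial C4 alcohol) | CC(C)(C)[Si](C)(C)Oc1ccc(/C=C/[C@H](C[C@@H](O[Si](C)(C)C(C)(C)C)CCc2ccc(O[Si](C)(C)C(C)(C)C)cc2)[C@@H]2[C@@H](c3ccc(O[Si](C(C)C)(C(C)C)C(C)C)cc3)O[C@@H](CCc3ccc(O[Si](C)(C)C(C)(C)C)cc3)C[C@H]2O)cc1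
F7 | step 20 | 4-nitrobenzoate of 30 (axial, 4S) | CC(C)(C)[Si](C)(C)Oc1ccc(/C=C/[C@H](C[C@@H](O[Si](C)(C)C(C)(C)C)CCc2ccc(O[Si](C)(C)C(C)(C)C)cc2)[C@@H]2[C@@H](c3ccc(O[Si](C(C)C)(C(C)C)C(C)C)cc3)O[C@@H](CCc3ccc(O[Si](C)(C)C(C)(C)C)cc3)C[C@@H]2OC(=O)c2ccc(cc2)[N+](=O)[O-])cc1
A1 | alternative 1 | 2,6-cis-4-methylene-1,3-dioxane with a 4-mesyloxyphenyl group at C2, the arylethyl arm on the acetal carbon C6 and the full silylated side chain at C3 | CC(C)(C)[Si](C)(C)Oc1ccc(/C=C/[C@H](C[C@@H](O[Si](C)(C)C(C)(C)C)CCc2ccc(O[Si](C)(C)C(C)(C)C)cc2)[C@@H]2[C@@H](c3ccc(OS(C)(=O)=O)cc3)O[C@@H](CCc3ccc(O[Si](C)(C)C(C)(C)C)cc3)OC2=C)cc1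
A2 | alternative 1 | 2,6-cis-tetrahydropyran-4-one with the full side chain and a 4-mesyloxyphenyl group at C2 | CC(C)(C)[Si](C)(C)Oc1ccc(/C=C/[C@H](C[C@@H](O[Si](C)(C)C(C)(C)C)CCc2ccc(O[Si](C)(C)C(C)(C)C)cc2)[C@@H]2[C@@H](c3ccc(OS(C)(=O)=O)cc3)O[C@@H](CCc3ccc(O[Si](C)(C)C(C)(C)C)cc3)CC2=O)cc1
A3 | alternative 2 | (E)-1-[4-(TBS-oxy)phenyl]-3-(triethylsilyloxy)buta-1,3-diene carrying the silylated (1E,3S,5S)-diarylheptenyl chain on C2 of the diene | CC(C)(C)[Si](C)(C)Oc1ccc(/C=C(/C(=C)O[Si](CC)(CC)CC)[C@H](/C=C/c2ccc(O[Si](C)(C)C(C)(C)C)cc2)C[C@@H](O[Si](C)(C)C(C)(C)C)CCc2ccc(O[Si](C)(C)C(C)(C)C)cc2)cc1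
A4 | alternative 2 | 3-[4-(TBS-oxy)phenyl]propanal | O=CCCc1ccc(O[Si](C)(C)C(C)(C)C)cc1
A5 | alternative 2 | 2,6-cis-dihydropyran C3–C4 triethylsilyl enol ether with the full side chain | CC(C)(C)[Si](C)(C)Oc1ccc(/C=C/[C@H](C[C@@H](O[Si](C)(C)C(C)(C)C)CCc2ccc(O[Si](C)(C)C(C)(C)C)cc2)C2=C(O[Si](CC)(CC)CC)C[C@H](CCc3ccc(O[Si](C)(C)C(C)(C)C)cc3)O[C@@H]2c3ccc(O[Si](C)(C)C(C)(C)C)cc3)cc1
A6 | alternative 3 | open-chain C4,C6-diol with a free 4-hydroxybenzyl group on C3 and four silyl ethers | CC(C)(C)[Si](C)(C)Oc1ccc(/C=C/[C@H](C[C@@H](O[Si](C)(C)C(C)(C)C)CCc2ccc(O[Si](C)(C)C(C)(C)C)cc2)[C@H](Cc2ccc(O)cc2)[C@@H](O)C[C@@H](O)CCc2ccc(O[Si](C)(C)C(C)(C)C)cc2)cc1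
A7 | alternative 3 | blepharocalyxin C carrying four TBS ethers (three phenols and the C3' hydroxyl) | CC(C)(C)[Si](C)(C)Oc1ccc(/C=C/[C@H](C[C@@H](O[Si](C)(C)C(C)(C)C)CCc2ccc(O[Si](C)(C)C(C)(C)C)cc2)[C@@H]2[C@@H](c3ccc(O)cc3)O[C@@H](CCc3ccc(O[Si](C)(C)C(C)(C)C)cc3)C[C@@H]2O)cc1
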